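The hydroxyphthalide of ring B (lactone carbonyl C1, O2, lactol carbon C3 on C3a, C7–OH next to C7a) is treated as an 8-hydroxy-6-methoxyisocoumarin that has lost one carbon. Ozonolysis of the isocoumarin C3=C4 enol-lactone bond expels isocoumarin C3 as formic acid, turns C4 into an aryl aldehyde and lets the freed C1 carboxyl close on it, so the five-membered lactol and its O2–C3 bond arise in one operation. The precursor is the fully assembled ester: the isocoumarin whose C7 methylene already carries the ring A 2-hydroxy-4-methoxy-3,6-dimethylbenzoate. C3 is fixed as (R) afterwards by lipase dynamic kinetic resolution.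

Key step: step 9

Assumption: the lactol carbon C3 is a hemiacetal that can epimerise through its open formyl acid form; it is taken to do so at a useful rate only under weak-base catalysis (pyridine) and to hold its configuration in neutral, base-free, non-aqueous media at or below room temperature, and bases strong enough to ionise the phenol beside the acyloxymethyl group are avoided once the benzylic ester is in place, because that phenoxide could expel the ring A carboxylate.

Step 1
Reactants: 1 methyl orsellinate (methyl 2,4-dihydroxy-6-methylbenzoate)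
Product: 2 methyl 2-hydroxy-4-methoxy-6-methylbenzoate
Conditions: MeI (1.1 equiv), K2CO3, acetone, reflux
Reagents that add atoms: iodomethane, CI
Why: Williamson O-methylation should go to the 4-OH only, because the 2-OH is held in a hydrogen bond to the ester carbonyl and is far less acidic and nucleophilic.

Step 2
Reactants: 2 methyl 2-hydroxy-4-methoxy-6-methylbenzoate
Product: 4 methyl 2-hydroxy-3-(hydroxymethyl)-4-methoxy-6-methylbenzoate, via cyclic phenylboronate 3 (not isolated)
Conditions: PhB(OH)2, (CH2O)n, EtCO2H (cat.), toluene, reflux (Dean–Stark); then propane-1,3-diol, THF, rt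
Reagents that add atoms: paraformaldehyde (formaldehyde), C=O; phenylboronic acid, OB(O)c1ccccc1 (its boron and phenyl stay only in intermediate 3)
Why: Boronic-acid-templated ortho-hydroxymethylation delivers formaldehyde from the aryl boronate to the only free position ortho to the phenol (C3, also activated by the neighbouring methoxy group), and transesterification onto propane-1,3-diol then releases the salicyl alcohol.

Step 3
Reactants: 4 methyl 2-hydroxy-3-(hydroxymethyl)-4-methoxy-6-methylbenzoate
Product: 5 methyl 5-methoxy-2,2,7-trimethyl-4H-1,3-benzodioxine-8-carboxylate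
Conditions: Me2C(OMe)2, PPTS (cat.), acetone, rt
Reagents that add atoms: 2,2-dimethoxypropane, COC(C)(C)OC
Why: Acid-catalysed transketalisation should close the six-membered isopropylidene acetal over the phenol and the benzylic alcohol, masking both protic groups before the strong base of the next step.

Step 4
Reactants: 5 methyl 5-methoxy-2,2,7-trimethyl-4H-1,3-benzodioxine-8-carboxylate
Product: 7 8-O,7-CH2O-isopropylidene acetal of 8-hydroxy-7-(hydroxymethyl)-6-methoxyisocoumarin, via arylacetaldehyde 6 (not isolated)
Conditions: LiN(iPr)2 (1.2 equiv), THF, −78 °C; DMF, −78 → 0 °C; AcOH, then H2O; crude in toluene, TsOH (cat.), 4 Å sieves, 80 °C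
Reagents that add atoms: N,N-dimethylformamide, CN(C)C=O
Why: Lateral lithiation of the ortho-toluate gives the ester-stabilised toluate anion, which DMF formylates, and the enol of the resulting arylacetaldehyde then closes onto the neighbouring ester under anhydrous acid (enol lactonisation) to give the 3-unsubstituted isocoumarin; partial loss of the acetonide here would only anticipate step 5.

Step 5
Reactants: 7 8-O,7-CH2O-isopropylidene acetal of 8-hydroxy-7-(hydroxymethyl)-6-methoxyisocoumarin
Product: 8 8-hydroxy-7-(hydroxymethyl)-6-methoxy-1H-isochromen-1-one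
Conditions: 1 M HCl (aq, cat.), THF, rt
Reagents that add atoms: water, O
Why: Mild aqueous acid hydrolysis of the aryl alkyl ketal should be fast, helped by the hydrogen bond of the freed C8 phenol to the lactone carbonyl, while the enol lactone tolerates dilute acid at room temperature.

Step 6
Reactants: 9 methyl 2,4-dihydroxy-3,6-dimethylbenzoate
Product: 10 methyl 2-hydroxy-4-methoxy-3,6-dimethylbenzoate
Conditions: MeI (1.1 equiv), K2CO3, acetone, reflux
Reagents that add atoms: iodomethane, CI
Why: Williamson O-methylation again selects the non-chelated 4-OH over the ester-bonded 2-OH.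

Step 7
Reactants: 10 methyl 2-hydroxy-4-methoxy-3,6-dimethylbenzoate
Product: 11 2-hydroxy-4-methoxy-3,6-dimethylbenzoic acid
Conditions: KOH, DMSO/H2O, 80 °C; then 1 M HCl, 0 °C
Reagents that add atoms: potassium hydroxide, [K+].[OH-]
Why: Saponification of the hindered salicylate ester is driven by hot hydroxide in aqueous DMSO, and cold acidification avoids decarboxylation of the electron-rich acid.

Step 8
Reactants: 8 8-hydroxy-7-(hydroxymethyl)-6-methoxy-1H-isochromen-1-one; 11 2-hydroxy-4-methoxy-3,6-dimethylbenzoic acid (1.2 equiv)
Product: 12 (8-hydroxy-6-methoxy-1-oxo-1H-isochromen-7-yl)methyl 2-hydroxy-4-methoxy-3,6-dimethylbenzoate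
Conditions: PPh3, DIAD, THF, 0 °C → rt
Reagents that add atoms: none
Why: Mitsunobu esterification activates the primary benzylic alcohol as its alkoxyphosphonium ion and lets the carboxylate of the much more acidic salicylic acid displace it, which avoids activating the doubly ortho-substituted acid and leaves the two chelated phenols untouched.

Step 9
Reactants: 12 (8-hydroxy-6-methoxy-1-oxo-1H-isochromen-7-yl)methyl 2-hydroxy-4-methoxy-3,6-dimethylbenzoate
Product: 16 racemic [(3RS)-3,7-dihydroxy-5-methoxy-1-oxo-1,3-dihydro-2-benzofuran-6-yl]methyl 2-hydroxy-4-methoxy-3,6-dimethylbenzoate, via secondary ozonide 13 (not isolated), via formyl mixed anhydride 14 (not isolated), via formylbenzoic acid 15 (not isolated)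
Conditions: O3 (1.0 equiv, titrated CH2Cl2 solution), CH2Cl2, −78 °C; PPh3, −78 °C → rt; then THF/H2O, rt
Reagents that add atoms: ozone, [O-][O+]=O
Why: Ozone adds across isocoumarin C3=C4 in a 1,3-dipolar cycloaddition, the primary ozonide fragments and recombines (Criegee mechanism) to ozonide 13, and PPh3 reduction leaves the aryl aldehyde at former C4 together with the aroyl formyl mixed anhydride 14. Water attacks the unhindered formyl carbon of 14, so former C3 leaves as formic acid and the C1 carboxyl of 15 is set free. A carboxyl oxygen then adds to the ortho aldehyde in a 5-exo-trig closure, forming the O2–C3 bond and the five-membered lactol ring in place of the six-membered enol lactone. The closest known reaction type is the ozonolysis of isocoumarins and other enol lactones to ortho-formyl or ortho-acyl benzoic acids, which exist as 3-hydroxyphthalides. The new stereocentre C3 forms without any controlling element and is taken racemic on purpose, since step 10 sets it. The step needs chemoselectivity for the enol-lactone alkene over the two oxygenated arenes, which should come from its being the only non-aromatic C=C, from the chelated phenols and ester groups that damp both arenes, and from metering one equivalent of ozone at −78 °C.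

Step 10
Reactants: 16 racemic [(3RS)-3,7-dihydroxy-5-methoxy-1-oxo-1,3-dihydro-2-benzofuran-6-yl]methyl 2-hydroxy-4-methoxy-3,6-dimethylbenzoate
Product: 17 [(3R)-3-acetoxy-7-hydroxy-5-methoxy-1-oxo-1,3-dihydro-2-benzofuran-6-yl]methyl 2-hydroxy-4-methoxy-3,6-dimethylbenzoate
Conditions: immobilised Burkholderia cepacia lipase, vinyl acetate, pyridine (cat.), toluene/THF, 35 °C
Reagents that add atoms: vinyl acetate, C=COC(C)=O
Why: Lipase-catalysed dynamic kinetic resolution by irreversible transesterification: pyridine-catalysed ring–chain tautomerism through 15 keeps the lactol enantiomers in equilibrium while the enzyme acetylates one of them, expected to be (R) from the empirical size rule for lipase acylation of secondary alcohols (aryl carbon C3a as the large, ring oxygen O2 as the medium substituent) and to be confirmed in a small enzyme screen, so the enzyme sets C3, and the chelated phenols and the hindered benzoate are not lipase substrates.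

Step 11
Reactants: 17 [(3R)-3-acetoxy-7-hydroxy-5-methoxy-1-oxo-1,3-dihydro-2-benzofuran-6-yl]methyl 2-hydroxy-4-methoxy-3,6-dimethylbenzoate
Product: 18 [(3R)-3,7-dihydroxy-5-methoxy-1-oxo-1,3-dihydro-2-benzofuran-6-yl]methyl 2-hydroxy-4-methoxy-3,6-dimethylbenzoate (target)
Conditions: immobilised Burkholderia cepacia lipase, n-BuOH, MTBE/THF, 0–10 °C; filtration, evaporation below 20 °C
Reagents that add atoms: none
Why: Lipase-catalysed alcoholysis cleaves the acetyl C–O bond and not the C3–O bond, so the (R) configuration should be retained, and the cold, base-free, non-aqueous medium offers ring–chain epimerisation no catalyst.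

Compound list
1 | methyl orsellinate (methyl 2,4-dihydroxy-6-methylbenzoate) | COC(=O)c1c(C)cc(O)cc1O | starting material
2 | methyl 2-hydroxy-4-methoxy-6-methylbenzoate | COC(=O)c1c(C)cc(OC)cc1O | intermediate
3 | methyl 5-methoxy-7-methyl-2-phenyl-4H-1,3,2-benzodioxaborinine-8-carboxylate (cyclic phenylboronate of 4) | COC(=O)c1c(C)cc(OC)c2COB(c3ccccc3)Oc12 | intermediate (not isolated)
4 | methyl 2-hydroxy-3-(hydroxymethyl)-4-methoxy-6-methylbenzoate | COC(=O)c1c(C)cc(OC)c(CO)c1O | intermediate
5 | methyl 5-methoxy-2,2,7-trimethyl-4H-1,3-benzodioxine-8-carboxylate (acetonide of 4) | COC(=O)c1c(C)cc(OC)c2COC(C)(C)Oc12 | intermediate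
6 | methyl 5-methoxy-2,2-dimethyl-7-(2-oxoethyl)-4H-1,3-benzodioxine-8-carboxylate | COC(=O)c1c(CC=O)cc(OC)c2COC(C)(C)Oc12 | intermediate (not isolated)
7 | 8-O,7-CH2O-isopropylidene acetal of 8-hydroxy-7-(hydroxymethyl)-6-methoxyisocoumarin (isocoumarin fused at C7/C8 to a 2,2-dimethyl-1,3-dioxine) | COc1cc2C=COC(=O)c2c2OC(C)(C)OCc12 | intermediate
8 | 8-hydroxy-7-(hydroxymethyl)-6-methoxy-1H-isochromen-1-one | COc1cc2C=COC(=O)c2c(O)c1CO | intermediate
9 | methyl 2,4-dihydroxy-3,6-dimethylbenzoate | COC(=O)c1c(C)cc(O)c(C)c1O | starting material
10 | methyl 2-hydroxy-4-methoxy-3,6-dimethylbenzoate | COC(=O)c1c(C)cc(OC)c(C)c1O | intermediate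
11 | 2-hydroxy-4-methoxy-3,6-dimethylbenzoic acid | Cc1cc(OC)c(C)c(O)c1C(=O)O | intermediate
12 | (8-hydroxy-6-methoxy-1-oxo-1H-isochromen-7-yl)methyl 2-hydroxy-4-methoxy-3,6-dimethylbenzoate (key-step precursor) | COc1cc(C)c(C(=O)OCc2c(OC)cc3C=COC(=O)c3c2O)c(O)c1C | intermediate
13 | secondary ozonide (1,2,4-trioxolane across isocoumarin C3 and C4) of 12 | COc1cc(C)c(C(=O)OCc2c(OC)cc3C4OOC(O4)OC(=O)c3c2O)c(O)c1C | intermediate (not isolated)
14 | 6-formyl-2-hydroxy-4-methoxy-3-{[(2-hydroxy-4-methoxy-3,6-dimethylbenzoyl)oxy]methyl}benzoic formic anhydride | COc1cc(C)c(C(=O)OCc2c(OC)cc(C=O)c(C(=O)OC=O)c2O)c(O)c1C | intermediate (not isolated)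
15 | 6-formyl-2-hydroxy-4-methoxy-3-{[(2-hydroxy-4-methoxy-3,6-dimethylbenzoyl)oxy]methyl}benzoic acid | COc1cc(C)c(C(=O)OCc2c(OC)cc(C=O)c(C(=O)O)c2O)c(O)c1C | intermediate (not isolated)
16 | racemic [(3RS)-3,7-dihydroxy-5-methoxy-1-oxo-1,3-dihydro-2-benzofuran-6-yl]methyl 2-hydroxy-4-methoxy-3,6-dimethylbenzoate | COc1cc(C)c(C(=O)OCc2c(OC)cc3c(c2O)C(=O)OC3O)c(O)c1C | intermediate
17 | [(3R)-3-acetoxy-7-hydroxy-5-methoxy-1-oxo-1,3-dihydro-2-benzofuran-6-yl]methyl 2-hydroxy-4-methoxy-3,6-dimethylbenzoate | COc1cc(C)c(C(=O)OCc2c(OC)cc3c(c2O)C(=O)O[C@H]3OC(C)=O)c(O)c1C | intermediate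
18 | [(3R)-3,7-dihydroxy-5-methoxy-1-oxo-1,3-dihydro-2-benzofuran-6-yl]methyl 2-hydroxy-4-methoxy-3,6-dimethylbenzoate | COc1cc(C)c(C(=O)OCc2c(OC)cc3c(c2O)C(=O)O[C@H]3O)c(O)c1C | target

Total step count: 11. Longest linear sequence: 9 steps (steps 1–5 and 8–11, from methyl orsellinate); steps 6 and 7 form the short ring A branch.

Steps most likely to fail

Step 9. The danger is oxidation of the electron-rich arenes (ring A above all) by ozone in competition with cleavage of the enol-lactone alkene, and over-oxidation of the new aldehyde. The fallback sets out from 12 and replaces ozone by a Lemieux–Johnson cleavage with catalytic OsO4, NaIO4 and 2,6-lutidine in dioxane/water. OsO4 leaves arenes alone and dihydroxylates the C3=C4 bond to the cis-3,4-dihydroxy-3,4-dihydroisocoumarin F1, which periodate cleaves in the same flask to the formyl mixed anhydride 14. Hydrolysis and lactol closure then proceed as in step 9, and the route is rejoined at 16.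

Step 10. The resolution may stop being dynamic because the lactol epimerises more slowly than it is acylated, or the lipase may discriminate poorly between the enantiomers of this hindered lactol. The fallback sets out from 16 and gives up catalytic enantioselection for physical separation: preparative supercritical-fluid chromatography on an immobilised polysaccharide chiral phase with CO2 and an aprotic modifier (MeCN) below room temperature. The (S)-lactol is re-equilibrated with catalytic pyridine in toluene and recycled, and the (R)-lactol collected is the target, so the route is rejoined at 18 and step 11 is not needed; no new compound is made (F0).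

Step 4. The lateral carbanion may be lost to Claisen-type self-condensation with unreacted ester or to proton transfer before formyl transfer is complete, and the DMF adduct may not collapse cleanly to the enol lactone. The fallback sets out from 5 and brings in the extra carbon at the carboxyl level: the toluate anion (LiN(iPr)2, THF, −78 °C) is trapped with CO2, a fast and irreversible carboxylation, to give the arylacetic acid F2. BH3·SMe2 reduces the free acid in the presence of the hindered methyl ester to the primary alcohol F3, and Dess–Martin periodinane buffered with NaHCO3 oxidises it to the arylacetaldehyde 6. There the route is rejoined, and the acid-mediated enol lactonisation of step 4 gives 7.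

Further compounds
F1 | step 9 | (3,4,8-trihydroxy-6-methoxy-1-oxo-3,4-dihydro-1H-isochromen-7-yl)methyl 2-hydroxy-4-methoxy-3,6-dimethylbenzoate (racemic cis-3,4-diol, one enantiomer drawn) | COc1cc(C)c(C(=O)OCc2c(OC)cc3[C@H](O)[C@H](O)OC(=O)c3c2O)c(O)c1C
F0 | step 10 | none | none
F2 | step 4 | 2-[5-methoxy-8-(methoxycarbonyl)-2,2-dimethyl-4H-1,3-benzodioxin-7-yl]acetic acid | COC(=O)c1c(CC(=O)O)cc(OC)c2COC(C)(C)Oc12
F3 | step 4 | methyl 7-(2-hydroxyethyl)-5-methoxy-2,2-dimethyl-4H-1,3-benzodioxine-8-carboxylate | COC(=O)c1c(CCO)cc(OC)c2COC(C)(C)Oc12
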